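Kanzonol I's only stereocentre, C3, is stereogenic solely because its two CH2 arms end on different atoms of one ring: C2 on O1 and C4 on C4a of an A ring that derives from a C2v-symmetric phenol. Hydrogenation, the usual way to set C3, is barred by the prenyl and chromene alkenes. C2–C3–C4 are therefore taken from a prochiral 3-aryloxetane that already carries the B-ring chromene. The key step is a catalytic enantioselective, strain-releasing bromide opening of this achiral oxetane: it sets C3 and gives a 1,3-bromohydrin with two distinguishable ends. The alcohol end is then joined to O1 by Mitsunobu etherification of the ortho-iodinated A-ring phenol, and the bromide end to C4a by Parham cyclisation.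

Key step: step 8

Remark: the SMILES is read as the (3R)-isoflavan (CIP order at C3: C2 > C1′ > C4 > H); isoflavan numbering is used, and the antipode of the squaramide catalyst in step 8 is chosen to give the R bromohydrin.

**Step 1**
Reactants: 1 1,3-dimethoxybenzene
Product: 3 1,3-dimethoxy-2-(3-methylbut-2-en-1-yl)benzene, via 2-lithio-1,3-dimethoxybenzene 2 (not isolated)
Conditions: n-BuLi, THF, 0 °C → rt; then prenyl bromide, −78 °C → rt
Reagents that add atoms: prenyl bromide (1-bromo-3-methylbut-2-ene), CC(C)=CCBr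
Why: Directed ortho-metalation between the two methoxy groups followed by SN2 alkylation of the aryllithium with the allylic bromide should give the 2-prenyl compound.

**Step 2**
Reactants: 3 1,3-dimethoxy-2-(3-methylbut-2-en-1-yl)benzene
Product: 5 3,5-dimethoxy-4-(3-methylbut-2-en-1-yl)phenol, via aryl pinacol boronate 4 (not isolated)
Conditions: [Ir(OMe)(cod)]2 (1.5 mol %), dtbpy (3 mol %), B2pin2 (1.0 equiv), THF, 60 °C; then NaOH (aq), H2O2 (aq), 0 °C → rt
Reagents that add atoms: hydrogen peroxide, OO
Why: Sterically controlled iridium-catalysed C–H borylation should go to the only ring C–H that has no ortho substituent, and oxidation of the C–B bond in the same flask should give the C2v-symmetric phenol.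

**Step 3**
Reactants: 5 3,5-dimethoxy-4-(3-methylbut-2-en-1-yl)phenol
Product: 6 2-iodo-3,5-dimethoxy-4-(3-methylbut-2-en-1-yl)phenol
Conditions: NIS (1.0 equiv), CH2Cl2, −40 °C → 0 °C
Reagents that add atoms: N-iodosuccinimide, O=C1CCC(=O)N1I
Why: Electrophilic aromatic iodination of a phloroglucinol-type ring should be faster than attack on the prenyl alkene, and the two ortho positions are equivalent by symmetry, so only one mono-iodide can form.

**Step 4**
Reactants: 7 4-bromobenzene-1,3-diol (4-bromoresorcinol)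
Product: 8 2-bromo-5-[(triisopropylsilyl)oxy]phenol
Conditions: TIPSCl (1.0 equiv), imidazole, DMF, −20 °C → 0 °C
Reagents that add atoms: chlorotriisopropylsilane, CC(C)[Si](Cl)(C(C)C)C(C)C
Why: Silyl ether formation under steric control should take the bulky silyl chloride to the hydroxyl remote from bromine, since the hydroxyl flanked by bromine is shielded.

**Step 5**
Reactants: 8 2-bromo-5-[(triisopropylsilyl)oxy]phenol
Product: 9 {4-bromo-3-[(2-methylbut-3-yn-2-yl)oxy]phenoxy}triisopropylsilane
Conditions: 3-chloro-3-methylbut-1-yne, DBU, CuCl2·2H2O (1 mol %), MeCN, 0 °C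
Reagents that add atoms: 3-chloro-3-methylbut-1-yne, C#CC(C)(C)Cl
Why: Copper-catalysed propargylic etherification of a phenol with a tertiary propargylic chloride is reliable for hindered phenols and should leave the aryl silyl ether intact at 0 °C.

**Step 6**
Reactants: 9 {4-bromo-3-[(2-methylbut-3-yn-2-yl)oxy]phenoxy}triisopropylsilane
Product: 13 8-bromo-2,2-dimethyl-5-[(triisopropylsilyl)oxy]-2H-chromene, via allenyl cyclohexadienone 10 (not isolated), via 2-allenylphenol 11 (not isolated), via o-quinone methide 12 (not isolated)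
Conditions: o-xylene, 150 °C (sealed tube)
Reagents that add atoms: none
Why: The aryl propargyl ether Claisen rearrangement ([3,3]) can only go to the free ortho carbon between the two oxygens because the other ortho carbon bears bromine, and enolisation, 1,5-hydrogen shift and oxa-6π electrocyclisation should then give the 2,2-dimethylchromene.

**Step 7**
Reactants: 13 8-bromo-2,2-dimethyl-5-[(triisopropylsilyl)oxy]-2H-chromene; 14 3-iodooxetane
Product: 16 3-{2,2-dimethyl-5-[(triisopropylsilyl)oxy]-2H-chromen-8-yl}oxetane, via oxetan-3-ylzinc iodide 15 (not isolated)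
Conditions: 14, Zn dust, LiCl, THF, 40 °C; then 13, Pd(OAc)2 (2 mol %), CPhos (4 mol %), THF, 50 °C
Reagents that add atoms: none
Why: Negishi coupling of a secondary cycloalkylzinc halide with an ortho-alkoxy aryl bromide should give the 3-aryloxetane, β-hydride elimination from the oxetanyl–palladium species being disfavoured by ring strain.

**Step 8**
Reactants: 16 3-{2,2-dimethyl-5-[(triisopropylsilyl)oxy]-2H-chromen-8-yl}oxetane
Product: 18 (2R)-3-bromo-2-{2,2-dimethyl-5-[(triisopropylsilyl)oxy]-2H-chromen-8-yl}propan-1-ol, via bromo trimethylsilyl ether 17 (not isolated)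
Conditions: chiral arylpyrrolidine-derived squaramide hydrogen-bond donor (5 mol %), Me3SiBr (1.3 equiv), t-BuOMe, −80 °C; then Et3N, MeOH, −80 °C → 0 °C; citric acid (cat.), MeOH, 0 °C
Reagents that add atoms: bromotrimethylsilane, C[Si](C)(C)Br
Why: Me3SiBr silylates the oxetane oxygen and the chiral squaramide binds the bromide, so that a silyloxetanium ion paired with catalyst-bound bromide is formed and bromide is delivered by SN2 attack to one of the two enantiotopic CH2 groups, the release of about 25 kcal/mol of ring strain making the opening irreversible. The closest known reaction type is exactly this hydrogen-bond-donor-catalysed enantioselective silyl bromide opening of 3-substituted oxetanes, 3-aryl cases included. No ring is closed; the four-membered ring is opened, and methanolysis of the silyl ether then frees the alcohol without base, so that the bromohydrin cannot close back to the oxetane. C3 becomes stereogenic only through the choice between its two CH2 arms, and this choice is under catalyst control (the catalyst enantiomer that leads to R is used). The step needs enantiotopic-group selectivity and must outrun the uncatalysed opening as well as participation by the electron-rich aryl group or by the neighbouring chromene oxygen; the very low temperature, the weakly polar ether solvent and the acceleration of the catalysed pathway should secure this, while the aryl silyl ether and the chromene alkene should be inert to Me3SiBr at −80 °C.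

**Step 9**
Reactants: 6 2-iodo-3,5-dimethoxy-4-(3-methylbut-2-en-1-yl)phenol; 18 (2R)-3-bromo-2-{2,2-dimethyl-5-[(triisopropylsilyl)oxy]-2H-chromen-8-yl}propan-1-ol
Product: 19 8-{(2R)-1-bromo-3-[2-iodo-3,5-dimethoxy-4-(3-methylbut-2-en-1-yl)phenoxy]propan-2-yl}-2,2-dimethyl-5-[(triisopropylsilyl)oxy]-2H-chromene
Conditions: PPh3, DIAD, THF, 0 °C → rt
Reagents that add atoms: none
Why: In this Mitsunobu etherification the acidic ortho-iodophenol should displace the activated primary hydroxyl by SN2 at CH2 (the future C2–O1 bond), while the alkyl bromide is inert and the stereocentre is not involved.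

**Step 10**
Reactants: 19 8-{(2R)-1-bromo-3-[2-iodo-3,5-dimethoxy-4-(3-methylbut-2-en-1-yl)phenoxy]propan-2-yl}-2,2-dimethyl-5-[(triisopropylsilyl)oxy]-2H-chromene
Product: 21 8-[(3R)-5,7-dimethoxy-6-(3-methylbut-2-en-1-yl)-3,4-dihydro-2H-chromen-3-yl]-2,2-dimethyl-5-[(triisopropylsilyl)oxy]-2H-chromene, via aryllithium 20 (not isolated)
Conditions: n-BuLi (1.05 equiv), THF, −100 °C; then −100 °C → rt
Reagents that add atoms: none
Why: In this Parham cyclisation iodine–lithium exchange at the aryl iodide should be far faster than any reaction of the primary alkyl bromide, and the aryllithium should then close the C4–C4a bond by 6-exo-tet SN2 displacement of bromide without touching C3.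

**Step 11**
Reactants: 21 8-[(3R)-5,7-dimethoxy-6-(3-methylbut-2-en-1-yl)-3,4-dihydro-2H-chromen-3-yl]-2,2-dimethyl-5-[(triisopropylsilyl)oxy]-2H-chromene
Product: 22 Kanzonol I, 8-[(3R)-5,7-dimethoxy-6-(3-methylbut-2-en-1-yl)-3,4-dihydro-2H-chromen-3-yl]-2,2-dimethyl-2H-chromen-5-ol
Conditions: TBAF, THF, 0 °C; aq NH4Cl
Reagents that add atoms: none
Why: Fluoride cleavage of the aryl silyl ether is neither acidic nor reducing and should spare the prenyl group, the chromene alkene and the stereocentre.

**Compound list**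

1 | 1,3-dimethoxybenzene | COc1cccc(OC)c1 | starting material
2 | 2-lithio-1,3-dimethoxybenzene | COc1cccc(OC)c1[Li] | intermediate
3 | 1,3-dimethoxy-2-(3-methylbut-2-en-1-yl)benzene | COc1cccc(OC)c1CC=C(C)C | intermediate
4 | 2-[3,5-dimethoxy-4-(3-methylbut-2-en-1-yl)phenyl]-4,4,5,5-tetramethyl-1,3,2-dioxaborolane | COc1cc(B2OC(C)(C)C(C)(C)O2)cc(OC)c1CC=C(C)C | intermediate
5 | 3,5-dimethoxy-4-(3-methylbut-2-en-1-yl)phenol | COc1cc(O)cc(OC)c1CC=C(C)C | intermediate
6 | 2-iodo-3,5-dimethoxy-4-(3-methylbut-2-en-1-yl)phenol | Oc1cc(OC)c(CC=C(C)C)c(OC)c1I | intermediate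
7 | 4-bromobenzene-1,3-diol (4-bromoresorcinol) | Oc1ccc(Br)c(O)c1 | starting material
8 | 2-bromo-5-[(triisopropylsilyl)oxy]phenol | Oc1cc(O[Si](C(C)C)(C(C)C)C(C)C)ccc1Br | intermediate
9 | {4-bromo-3-[(2-methylbut-3-yn-2-yl)oxy]phenoxy}triisopropylsilane | C#CC(C)(C)Oc1cc(O[Si](C(C)C)(C(C)C)C(C)C)ccc1Br | intermediate
10 | 6-bromo-2-(3-methylbuta-1,2-dien-1-yl)-3-[(triisopropylsilyl)oxy]cyclohexa-3,5-dien-1-one | O=C1C(Br)=CC=C(O[Si](C(C)C)(C(C)C)C(C)C)C1C=C=C(C)C | intermediate
11 | 6-bromo-2-(3-methylbuta-1,2-dien-1-yl)-3-[(triisopropylsilyl)oxy]phenol | CC(C)=C=Cc1c(O)c(Br)ccc1O[Si](C(C)C)(C(C)C)C(C)C | intermediate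
12 | 2-bromo-6-(3-methylbut-2-en-1-ylidene)-5-[(triisopropylsilyl)oxy]cyclohexa-2,4-dien-1-one | CC(C)=CC=C1C(=O)C(Br)=CC=C1O[Si](C(C)C)(C(C)C)C(C)C | intermediate
13 | 8-bromo-2,2-dimethyl-5-[(triisopropylsilyl)oxy]-2H-chromene | CC1(C)C=Cc2c(O[Si](C(C)C)(C(C)C)C(C)C)ccc(Br)c2O1 | intermediate
14 | 3-iodooxetane | IC1COC1 | starting material
15 | oxetan-3-ylzinc iodide | I[Zn]C1COC1 | intermediate
16 | 3-{2,2-dimethyl-5-[(triisopropylsilyl)oxy]-2H-chromen-8-yl}oxetane | CC1(C)C=Cc2c(O[Si](C(C)C)(C(C)C)C(C)C)ccc(C3COC3)c2O1 | intermediate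
17 | {(2R)-3-bromo-2-[2,2-dimethyl-5-(triisopropylsilyloxy)-2H-chromen-8-yl]propoxy}trimethylsilane | BrC[C@H](c1ccc(O[Si](C(C)C)(C(C)C)C(C)C)c2c1OC(C)(C)C=C2)CO[Si](C)(C)C | intermediate
18 | (2R)-3-bromo-2-{2,2-dimethyl-5-[(triisopropylsilyl)oxy]-2H-chromen-8-yl}propan-1-ol | BrC[C@H](c1ccc(O[Si](C(C)C)(C(C)C)C(C)C)c2c1OC(C)(C)C=C2)CO | intermediate
19 | 8-{(2R)-1-bromo-3-[2-iodo-3,5-dimethoxy-4-(3-methylbut-2-en-1-yl)phenoxy]propan-2-yl}-2,2-dimethyl-5-[(triisopropylsilyl)oxy]-2H-chromene | BrC[C@H](c1ccc(O[Si](C(C)C)(C(C)C)C(C)C)c2c1OC(C)(C)C=C2)COc1cc(OC)c(CC=C(C)C)c(OC)c1I | intermediate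
20 | aryllithium from 19 (lithium in place of iodine) | BrC[C@H](c1ccc(O[Si](C(C)C)(C(C)C)C(C)C)c2c1OC(C)(C)C=C2)COc1cc(OC)c(CC=C(C)C)c(OC)c1[Li] | intermediate
21 | 8-[(3R)-5,7-dimethoxy-6-(3-methylbut-2-en-1-yl)-3,4-dihydro-2H-chromen-3-yl]-2,2-dimethyl-5-[(triisopropylsilyl)oxy]-2H-chromene | COc1cc2c(c(OC)c1CC=C(C)C)C[C@H](c1ccc(O[Si](C(C)C)(C(C)C)C(C)C)c3c1OC(C)(C)C=C3)CO2 | intermediate
22 | Kanzonol I, 8-[(3R)-5,7-dimethoxy-6-(3-methylbut-2-en-1-yl)-3,4-dihydro-2H-chromen-3-yl]-2,2-dimethyl-2H-chromen-5-ol | COc1cc2c(c(OC)c1CC=C(C)C)C[C@H](c1ccc(O)c3c1OC(C)(C)C=C3)CO2 | target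

**Totals**

Total step count: 11.
Longest linear sequence: 8 steps (7 → 22, steps 4 to 11); the A-ring branch (steps 1 to 3) joins at step 9.

**Steps most likely to fail**

Step 8 (key step). Enantiocontrol may erode if the silyloxetanium ion is opened without the catalyst, or if the electron-rich aryl group or the neighbouring chromene oxygen participates in the opening; such participation could also give rearranged bromides. The fallback replaces the oxetane desymmetrisation by an enzymatic desymmetrisation of the open-chain prochiral diol; it sets out from 13 and comes back at 18. Palladium-catalysed α-arylation of diethyl malonate with 13 (Pd(OAc)2, P(t-Bu)3, K3PO4, toluene, 80 °C) should give diethyl arylmalonate F1. Reduction with LiAlH4 (Et2O, 0 °C) should give the prochiral 2-aryl-propane-1,3-diol F2. Lipase-catalysed monoacetylation with vinyl acetate, with the enzyme chosen from a screen (Amano PS, PPL, CAL-B) for the required sense, should give the (S)-monoacetate F3. Appel bromination (CBr4, PPh3, CH2Cl2, 0 °C) should give the (R)-bromo acetate F4, and DIBAL-H (CH2Cl2, −78 °C) should remove the acetate without base to give 18.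

Step 10. The aryllithium may abstract the benzylic C3–H with loss of bromide (elimination to a 2-arylallyl ether) instead of displacing bromide, or it may be butylated by the 1-iodobutane formed in the exchange or quenched before ring closure. The fallback reverses the order of the two ring bonds, so that C4–C4a is made first by an intermolecular coupling and O1–C2 last; it sets out from 5 and 17 and comes back at 21. Phenol 5 is protected (MOMCl, i-Pr2NEt, CH2Cl2) as the methoxymethyl ether F5. n-BuLi (THF, 0 °C) should metalate F5 between the OMOM and OMe groups to give the aryllithium F6, which MgBr2·OEt2 converts into the aryl Grignard reagent F7. Copper-catalysed alkylation (Li2CuCl4 cat., THF/NMP, 0 °C → rt) with 17 (kept as the silyl ether by omitting the methanolysis of step 8, or remade from 18 with Me3SiCl/Et3N) should give the coupled product F8. Dilute HCl in MeOH (40 °C) removes the MOM and trimethylsilyl groups to give the phenol–alcohol F9, and Mitsunobu cyclisation (PPh3, DIAD, THF) should close O1–C2 to give 21.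

Step 2. The prenyl alkene may interfere with the iridium boryl catalyst through alkene hydroboration, double-bond isomerisation or allylic C–H borylation. The fallback inverts the order, oxygenating first and prenylating second; it sets out from 1 and comes back at 5. The same borylation of 1, now without an alkene present, should give the aryl boronate F10, which is oxidised (NaOH, H2O2) to 3,5-dimethoxyphenol F11 (also commercial). TIPSCl and imidazole give the silyl ether F12. n-BuLi (THF, 0 °C) should metalate F12 between the two methoxy groups, the bulky, non-coordinating silyl ether shielding the other positions, to give the aryllithium F13. CuBr·SMe2 and prenyl bromide should give the prenylated silyl ether F14, and TBAF gives 5.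

**Further compounds**

F1 | step 8 | diethyl 2-{2,2-dimethyl-5-[(triisopropylsilyl)oxy]-2H-chromen-8-yl}malonate | CCOC(=O)C(C(=O)OCC)c1ccc(O[Si](C(C)C)(C(C)C)C(C)C)c2c1OC(C)(C)C=C2
F2 | step 8 | 2-{2,2-dimethyl-5-[(triisopropylsilyl)oxy]-2H-chromen-8-yl}propane-1,3-diol | OCC(CO)c1ccc(O[Si](C(C)C)(C(C)C)C(C)C)c2c1OC(C)(C)C=C2
F3 | step 8 | (2S)-3-hydroxy-2-{2,2-dimethyl-5-[(triisopropylsilyl)oxy]-2H-chromen-8-yl}propyl acetate | OC[C@H](c1ccc(O[Si](C(C)C)(C(C)C)C(C)C)c2c1OC(C)(C)C=C2)COC(C)=O
F4 | step 8 | (2R)-3-bromo-2-{2,2-dimethyl-5-[(triisopropylsilyl)oxy]-2H-chromen-8-yl}propyl acetate | BrC[C@H](c1ccc(O[Si](C(C)C)(C(C)C)C(C)C)c2c1OC(C)(C)C=C2)COC(C)=O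
F5 | step 10 | 1,3-dimethoxy-5-(methoxymethoxy)-2-(3-methylbut-2-en-1-yl)benzene | COCOc1cc(OC)c(CC=C(C)C)c(OC)c1
F6 | step 10 | 2-lithio derivative of F5 (lithium between OMOM and OMe) | COCOc1cc(OC)c(CC=C(C)C)c(OC)c1[Li]
F7 | step 10 | [2,4-dimethoxy-6-(methoxymethoxy)-3-(3-methylbut-2-en-1-yl)phenyl]magnesium bromide | COCOc1cc(OC)c(CC=C(C)C)c(OC)c1[Mg]Br
F8 | step 10 | {(2R)-3-[2,4-dimethoxy-6-(methoxymethoxy)-3-(3-methylbut-2-en-1-yl)phenyl]-2-[2,2-dimethyl-5-(triisopropylsilyloxy)-2H-chromen-8-yl]propoxy}trimethylsilane | COCOc1cc(OC)c(CC=C(C)C)c(OC)c1C[C@H](c1ccc(O[Si](C(C)C)(C(C)C)C(C)C)c2c1OC(C)(C)C=C2)CO[Si](C)(C)C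
F9 | step 10 | 2-{(2R)-3-hydroxy-2-[2,2-dimethyl-5-(triisopropylsilyloxy)-2H-chromen-8-yl]propyl}-3,5-dimethoxy-4-(3-methylbut-2-en-1-yl)phenol | Oc1cc(OC)c(CC=C(C)C)c(OC)c1C[C@H](c1ccc(O[Si](C(C)C)(C(C)C)C(C)C)c2c1OC(C)(C)C=C2)CO
F10 | step 2 | 2-(3,5-dimethoxyphenyl)-4,4,5,5-tetramethyl-1,3,2-dioxaborolane | COc1cc(B2OC(C)(C)C(C)(C)O2)cc(OC)c1
F11 | step 2 | 3,5-dimethoxyphenol | COc1cc(O)cc(OC)c1
F12 | step 2 | (3,5-dimethoxyphenoxy)triisopropylsilane | COc1cc(O[Si](C(C)C)(C(C)C)C(C)C)cc(OC)c1
F13 | step 2 | 4-lithio derivative of F12 (lithium between the two OMe groups) | [Li]c1c(OC)cc(O[Si](C(C)C)(C(C)C)C(C)C)cc1OC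
F14 | step 2 | [3,5-dimethoxy-4-(3-methylbut-2-en-1-yl)phenoxy]triisopropylsilane | COc1cc(O[Si](C(C)C)(C(C)C)C(C)C)cc(OC)c1CC=C(C)C
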